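**Retrosynthetic overview**
- Target 6 ← acid cyclodehydration of o-hydroxyaryl 1,3-diketone 4, closing the O1–C2 bond; the pyranone ring C is formed last, and rings A and B are bought intact.
- Diketone 4 ← Baker–Venkataraman O→C aroyl shift of aryl ester 3.
- Ester 3 ← intermolecular aryl C–O bond formation (key step): ketone-directed ortho C–H aroyloxylation of acetophenone 1 with benzoic acid 2. The oxygen installed here becomes O1 of the flavone.

Assumption: the target (5,6,7,3',4',5'-hexamethoxyflavone) has no stereocentre, so "single enantiomer" is taken to mean the achiral compound itself.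

**Step 1**
Reactants: 1 1-(2,3,4-trimethoxyphenyl)ethan-1-one (2',3',4'-trimethoxyacetophenone); 2 3,4,5-trimethoxybenzoic acid
Product: 3 2-acetyl-3,4,5-trimethoxyphenyl 3,4,5-trimethoxybenzoate
Conditions: 2 (1.5 equiv), [RuCl2(p-cymene)]2 (5 mol%), AgSbF6 (20 mol%), K2S2O8 (2.0 equiv), ClCH2CH2Cl, 100 °C, 24 h
Reagents that add atoms: none
Why: Proposed new method: ketone-directed ortho C–H aroyloxylation of a free aryl ketone with a free arenecarboxylic acid, in which the cationic divalent ruthenium aroate (all silver is removed as AgCl) binds the acetyl oxygen of 1, carboxylate-assisted metalation at C6 (the only ortho C–H of 1, and unhindered, whereas the ortho C–H bonds of 2 are each flanked by OMe) gives a five-membered ruthenacycle already carrying the 3,4,5-trimethoxybenzoate ligand, persulfate oxidises it to tetravalent ruthenium, and C–O reductive elimination releases 3, whose di-ortho-substituted, twisted ketone no longer holds the metal; the closest known reaction type is ruthenium-catalysed carbonyl-directed ortho C–H benzoxylation of anilides and benzamides with aromatic acids, together with ketone-directed ortho C–H hydroxylation (trifluoroacetoxylation) of aryl ketones.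

**Step 2**
Reactants: 3 2-acetyl-3,4,5-trimethoxyphenyl 3,4,5-trimethoxybenzoate
Product: 4 1-(6-hydroxy-2,3,4-trimethoxyphenyl)-3-(3,4,5-trimethoxyphenyl)propane-1,3-dione
Conditions: LiN(SiMe3)2 (3.0 equiv), THF, −78 °C to rt, 2 h; then 1 M HCl
Reagents that add atoms: none
Why: Baker–Venkataraman rearrangement, in which the lithium enolate of the acetyl group attacks the neighbouring aroate carbonyl through a six-membered transition state and the aroyl group moves from O to C, driven by formation of the phenoxide/β-diketonate dianion, while the non-nucleophilic amide base does not simply cleave the aryl ester and the methyl ethers are inert.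

**Step 3**
Reactants: 4 1-(6-hydroxy-2,3,4-trimethoxyphenyl)-3-(3,4,5-trimethoxyphenyl)propane-1,3-dione
Product: 6 5,6,7-trimethoxy-2-(3,4,5-trimethoxyphenyl)-4H-chromen-4-one (CNP0295246.0), via 2-hydroxyflavanone hemiketal 5 (not isolated)
Conditions: H2SO4 (10 mol%), AcOH, 95 °C, 1 h
Reagents that add atoms: none
Why: Acid-catalysed cyclodehydration of an o-hydroxyaryl 1,3-diketone (closing stage of the Baker–Venkataraman flavone synthesis), in which the single phenol adds to the ring-B-side carbonyl to give hemiketal 5 and loss of water gives the aromatic γ-pyrone; there is only one phenol and so only one ring closure, the racemic hemiketal centre is destroyed, and catalytic H2SO4 in AcOH for 1 h is too mild to cleave the 5-OMe.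

**Compound list**
1 | 1-(2,3,4-trimethoxyphenyl)ethan-1-one (2',3',4'-trimethoxyacetophenone) | CC(=O)c1ccc(OC)c(OC)c1OC | starting material
2 | 3,4,5-trimethoxybenzoic acid | COc1cc(C(=O)O)cc(OC)c1OC | starting material
3 | 2-acetyl-3,4,5-trimethoxyphenyl 3,4,5-trimethoxybenzoate | CC(=O)c1c(OC(=O)c2cc(OC)c(OC)c(OC)c2)cc(OC)c(OC)c1OC | intermediate
4 | 1-(6-hydroxy-2,3,4-trimethoxyphenyl)-3-(3,4,5-trimethoxyphenyl)propane-1,3-dione (drawn as the diketone; largely the chelated enol) | COc1cc(C(=O)CC(=O)c2c(O)cc(OC)c(OC)c2OC)cc(OC)c1OC | intermediate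
5 | 2-hydroxy-5,6,7-trimethoxy-2-(3,4,5-trimethoxyphenyl)chroman-4-one (racemic hemiketal, not isolated) | COc1cc(C2(O)CC(=O)c3c(OC)c(OC)c(OC)cc3O2)cc(OC)c1OC | intermediate
6 | 5,6,7-trimethoxy-2-(3,4,5-trimethoxyphenyl)-4H-chromen-4-one (achiral) | COc1cc(-c2cc(=O)c3c(OC)c(OC)c(OC)cc3o2)cc(OC)c1OC | target

**Totals**
Total step count: 3. Longest linear sequence: 3 steps (1 → 3 → 4 → 6). Steps 2 and 3 are kept as separate operations because crystallising diketone 4 removes ruthenium and silver residues before the final ring closure.

**Steps most likely to fail, with fallbacks**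

Most likely to fail is step 1, the proposed new C–H aroyloxylation. The ketone is a weak director and can be parked in an unproductive chelate with the 2-OMe. Persulfate may oxidise the electron-rich rings by radical-cation pathways. Acid 2 may undergo its own carboxylate-directed C–H functionalisation. The fallback uses only known chemistry; it sets out from 2 and comes back to the route at 3. Acid 2 is converted with SOCl2 (cat. DMF, toluene, 70 °C) into 3,4,5-trimethoxybenzoyl chloride F1. Separately, bought 3,4,5-trimethoxyphenol F2 is C-acetylated ortho to the hydroxyl with AcOH/BF3·OEt2 at 90 °C (aqueous work-up hydrolyses the boron chelate) to give 1-(6-hydroxy-2,3,4-trimethoxyphenyl)ethan-1-one F3. F3 is then O-acylated with F1 in pyridine with catalytic DMAP at rt to give ester 3. The aryl C–O bond is thus bought with the phenol instead of being made by C–H activation.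

Second is step 3. The 5-OMe lies peri to the carbonyl and is the ether most easily cleaved by acid, so partial demethylation would give a mixture. The fallback sets out from 4 and comes back at 6, changing the end-game to close-then-remethylate. Diketone 4 is heated in conc. HCl/AcOH at reflux so that ring closure and 5-O-demethylation both go to completion, giving 5-hydroxy-6,7-dimethoxy-2-(3,4,5-trimethoxyphenyl)-4H-chromen-4-one F7. This is re-methylated with Me2SO4/K2CO3 in refluxing acetone to give 6. A mixture of 6 and F7 from a partly failed step 3 can be treated in the same way.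

Third is step 2. Enolisation of the di-ortho-substituted ketone may be slow, so that ester cleavage or intermolecular acyl transfer competes with the O→C shift. The fallback sets out from 3 and comes back at 6, bypassing the diketone by an intramolecular ester Wittig reaction. Ester 3 is α-brominated with CuBr2 (EtOAc/CHCl3, reflux) to give 2-(2-bromoacetyl)-3,4,5-trimethoxyphenyl 3,4,5-trimethoxybenzoate F4. PPh3 in toluene at rt gives [2-oxo-2-(6-aroyloxy-2,3,4-trimethoxyphenyl)ethyl]triphenylphosphonium bromide F5. Aqueous Na2CO3/CH2Cl2 gives the stabilised acyl ylide F6, which is heated in toluene at reflux. The ylide carbon attacks the aroate carbonyl, and loss of the phosphine oxide forms the C2=C3 bond and gives flavone 6 directly, with the ester C–O bond retained as O1–C2.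

**Further compounds**
F1 | step 1 | 3,4,5-trimethoxybenzoyl chloride | COc1cc(C(Cl)=O)cc(OC)c1OC
F2 | step 1 | 3,4,5-trimethoxyphenol (bought) | COc1cc(O)cc(OC)c1OC
F3 | step 1 | 1-(6-hydroxy-2,3,4-trimethoxyphenyl)ethan-1-one | CC(=O)c1c(O)cc(OC)c(OC)c1OC
F4 | step 2 | 2-(2-bromoacetyl)-3,4,5-trimethoxyphenyl 3,4,5-trimethoxybenzoate | O=C(CBr)c1c(OC(=O)c2cc(OC)c(OC)c(OC)c2)cc(OC)c(OC)c1OC
F5 | step 2 | [2-oxo-2-(2,3,4-trimethoxy-6-(3,4,5-trimethoxybenzoyloxy)phenyl)ethyl]triphenylphosphonium bromide | [Br-].O=C(C[P+](c1ccccc1)(c1ccccc1)c1ccccc1)c1c(OC(=O)c2cc(OC)c(OC)c(OC)c2)cc(OC)c(OC)c1OC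
F6 | step 2 | 2-[2-(triphenyl-λ5-phosphanylidene)acetyl]-3,4,5-trimethoxyphenyl 3,4,5-trimethoxybenzoate (ylide) | O=C(C=P(c1ccccc1)(c1ccccc1)c1ccccc1)c1c(OC(=O)c2cc(OC)c(OC)c(OC)c2)cc(OC)c(OC)c1OC
F7 | step 3 | 5-hydroxy-6,7-dimethoxy-2-(3,4,5-trimethoxyphenyl)-4H-chromen-4-one | COc1cc(-c2cc(=O)c3c(O)c(OC)c(OC)cc3o2)cc(OC)c1OC
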